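**Remarks on the chemistry (assumptions)**

- Cembrane numbering is used throughout: ring carbons C1–C14; C15 on C1 carries C16 (carboxyl carbon) and C17 (methyl); C18 is the methyl on C4, C19 the exocyclic methylene on C8, C20 the methyl on C12.
- The target string reads as (1R,3R,4S,7R,11S,12S,15S). The oxirane has C10 and C13 trans, so it is the epoxide of an 11E olefin. The seco keto-aldehyde 28 and the macrocycle 30 are drawn with the same configurations at C1, C3, C4, C7 and C15 and with 11E geometry; no configurational correction is needed.
- Protecting groups in 28 and 30 are placed as 7-O-TBDPS and 16-O-TBS (with the 3,4-acetonide). Mild acid can then free the 3,4,16-triol while the allylic C7 oxygen stays blocked through the oxidation and the epoxidation. With the more labile silyl group on C7 the triol could not be unmasked selectively.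
- Both epoxidations need the L-fructose-derived ketone, the antipode of the common D-fructose-derived Shi catalyst; this follows from the D-catalyst giving (R,R)-epoxides from E-olefins. It is treated as a purchasable catalyst.
- For alternative 1 the C1=C14 ring olefin of A1 is assumed to be E.

## Structural features

The target is a cembranoid: a 14-membered carbocycle (C1–C14) bridged between C1 and C3 by a δ-lactone (C1–C15–C16(=O)–O–C3), which shares C1–C2–C3 with the large ring. The ring also carries a trisubstituted 11,12-oxirane, a 1,1-disubstituted exocyclic olefin at C8(=C19), a tertiary carbinol at C4 and an allylic secondary carbinol at C7. Of the seven stereocentres, C15/C1 are adjacent, C3/C4 are adjacent and 1,3 to C1 across C2, C7 is isolated by C5–C6, and the C11/C12 pair is isolated by two methylenes on each side. In the lactone chair the C4 chain on C3, C14 on C1 and C17 on C15 are all equatorial, so C15 has the thermodynamically preferred configuration. The fragile groups are the oxirane (acid, transannular attack by the C4 and C7 hydroxyls), the lactone (hydride, strong base, low-valent metals), the epimerisable C15 and the allylic C7–O bond beside the exocyclic methylene. The real difficulty is closing the 14-membered ring in the presence of these groups while relaying configuration between four remote stereo-units. The key step exploits the E-trisubstituted C11=C12 unit bearing C20: it is the retron of an aldehyde (C11) / methyl ketone (C12) reductive coupling. The segment C20–C12–C13–C14–C1(C15)–C2–C3 is the skeleton of limonene cut at its ring olefin.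

## Logic of the disconnections

**35 ⇒ 34 ⇒ 33.** The C7 O–Si bond is cut last, then the C11–O and C12–O bonds of the oxirane. The oxirane is the most acid-labile element, so it is installed in the penultimate step on the 11E olefin of 33. The forward step must transfer oxygen to one face of the trisubstituted olefin and leave the exocyclic olefin alone.

**33 ⇒ 31 ⇒ 30.** The acyl C16–O(C3) bond is cut by lowering C16 to the alcohol (31) and masking the three oxygens (30). A lactone cannot pass through low-valent titanium, hence the detour. The forward steps need an acid treatment that removes the cyclic ketal and the primary silyl ether but not the secondary one, and an oxidation that starts at the primary hydroxyl and stops at the lactone.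

**30 ⇒ 28.** The C11=C12 bond is cut to two carbonyls, opening the 14-membered ring. This removes the only large ring and creates no stereocentre. The forward step must be intramolecular, E-selective and confined to the two carbonyls.

**28 ⇒ 27 ⇒ 26 ⇒ 25 ⇒ 22 + 24.** The C12 ketone is masked as a ketal and the C11 aldehyde is carried as an ester; then the C7–C8 bond is cut. This detaches an achiral five-carbon arm (24) that brings C8–C11 and C19. The forward coupling must add an alkenyl metal to one face of the C7 aldehyde under catalyst control.

**22 ⇒ 20 ⇒ 19 ⇒ 18 ⇒ 17.** The C7 aldehyde is traced to a nitrile, and the ketal and silyl ether to the triol that comes from reducing a lactone. The lactone 17 is the relay compound that holds C3, C4 and C15. The forward reductions must distinguish lactone from nitrile, and later nitrile from everything else.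

**17 ⇒ 16 ⇒ 14 (through 15).** C15 is left to equilibration. The O–C3 bond is cut as a carboxylate opening of a 3,4-oxirane with inversion, and the oxirane is traced to the 3E olefin. One reagent-controlled epoxidation thus sets C3 and C4 and the lactone closes by itself. The forward step needs face control two atoms from C1 and exo opening at C3 rather than C4.

**14 ⇒ 13 ⇒ 11.** C16 is taken down to the terminal olefin carbon of the isopropenyl group. The forward hydroboration must select the 1,1-disubstituted olefin over the trisubstituted one and tolerate the nitrile; no control at C15 is required here.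

**11 ⇒ 9 + 10; 9 ⇒ 8 ⇒ 7 ⇒ 6 ⇒ 4 + 5.** C5–C6 is cut as an SN2 alkylation of a two-carbon nitrile anion, and C3=C4 as a stabilised-ylide olefination. The E geometry matters because it encodes the relative configuration of C3/C4. The olefination must also pick the aldehyde over the methyl ketone, which is then ketalised.

**4 ⇒ 2 (through 3) ⇒ 1; 24 ⇒ 23.** The C3 aldehyde and C12 ketone are the two ends of the cleaved ring olefin of 1, which supplies C1 with the right configuration. The forward oxidation must take the trisubstituted olefin and spare the isopropenyl group. The arm 24 comes from 23 by adding H–I across the alkyne.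

## Other disconnections considered

**Alternative 1:** The cut is C1–C15, made last on a preformed macrocycle. In the forward step the bromoacetal A1 (C3–O–CH(OEt)–CHBr–CH3 on a ring holding a C1=C14 olefin) would be treated with a tin or silicon hydride; the C15 radical adds 6-exo to C1 and the C14 radical is reduced, giving the lactol ethyl acetal A2 (Ueno–Stork cyclisation).
- In its favour: the tether forces the new C1–C15 bond cis to the C3–O bond. C16 arrives at the aldehyde level, so no lactone has to be reduced and re-oxidised; on this point it is better than the chosen plan.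
- Against it here: the radical is generated in a ring that already holds the oxirane and the exocyclic olefin, so transannular hydrogen transfer or addition is possible. C15 is set by a weakly biased radical conformer and cannot be equilibrated until the lactone exists. Turning A2 into the lactone needs acid or a strong oxidant next to the oxirane.
- Comparison: A1 presupposes a separate macrocyclisation and a catalyst-made C1, whereas the chosen plan buys C1 with the terpene. Mechanistically a radical chain replaces a metal-surface reductive coupling. The late-stage step count is about equal; the overall count is probably higher once A1 has to be built.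

**Alternative 2:** The cuts are C1–C14 and C15–C17, joining two halves. A chiral copper(I)–diphosphine catalyst would add the Grignard reagent A4 (C10–C14) to C1 of the E-enethioate A3, and the magnesium enolate would be methylated with iodomethane to give the open-chain thioester A5.
- In its favour: it is convergent. C1 and C15 are set kinetically in one operation, which is better than the thermodynamic correction of C15 used in the chosen plan. The thioester is already at the lactone oxidation level.
- Against it here: the catalyst must override the resident C3/C4 acetonide two atoms from the acceptor. Magnesium thioester enolates methylate slowly. A5 is still acyclic, so a second key step is needed to close the ring between the two allylic termini, followed by epoxidation and lactonisation.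
- Comparison: it is equal or better in convergence and in C15 control. It is worse in that the ring closure remains unsolved and the total count is unlikely to be lower.

**Alternative 3:** The cuts are C3–O(acyl), C4–O, C11–O and C12–O, all in one step. The macrocyclic 3E,11E-diene acid A6 would be treated with a chiral dioxirane; both olefins are epoxidised and the C16 carboxylate opens the 3,4-oxirane at C3 with inversion, giving the 7-O-TBS ether A7, one desilylation from the target.
- In its favour: it has the shortest endgame and no lactone masking. One catalyst antipode serves both olefins, since a (3S,4S)- and an (11S,12S)-oxirane are required. On step and protecting-group economy it is better than the chosen plan; on the epoxidation technology it is equal.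
- Against it here: A6 needs a macrocyclisation that tolerates a carboxyl group, so the carbonyl coupling cannot be used. C15 must be fixed before any lactone exists. Facial selectivity at two olefins and the C3-versus-C4 opening are all decided on the last, most valuable intermediate.
- Comparison: the chosen plan runs the same epoxy-acid lactonisation early on an acyclic compound, where the regiochemistry can be checked and C15 corrected. It pays for this with five masking and unmasking operations.

Key step: step 21

## Route

Step 1
Reactants: 1 (R)-(+)-limonene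
Product: 2 (4R)-limonene 1,2-oxide (cis/trans mixture)
Conditions: mCPBA (1.0 equiv), NaHCO3, CH2Cl2, 0 °C
Reagents that add atoms: 3-chloroperoxybenzoic acid (mCPBA), OOC(=O)c1cccc(Cl)c1
Why: Prilezhaev epoxidation; the peracid should attack the electron-richer trisubstituted ring olefin in preference to the isopropenyl group, and both oxirane diastereomers converge in step 2.

Step 2
Reactants: 2 (4R)-limonene 1,2-oxide
Product: 4 (3R)-6-oxo-3-(prop-1-en-2-yl)heptanal, via trans-1,2-diol 3 (not isolated)
Conditions: H5IO6 (1.2 equiv), THF/H2O, 0 °C → rt
Reagents that add atoms: water, O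
Why: Acid-mediated oxirane hydrolysis followed in the same pot by periodate glycol cleavage (Malaprade reaction); the stereocentre (later C1) is β to the aldehyde and γ to the ketone and should not be touched.

Step 3
Reactants: 4 (3R)-6-oxo-3-(prop-1-en-2-yl)heptanal; 5 ethyl 2-(triphenylphosphoranylidene)propanoate
Product: 6 ethyl (2E,5R)-2-methyl-8-oxo-5-(prop-1-en-2-yl)non-2-enoate
Conditions: CH2Cl2, rt
Reagents that add atoms: ethyl 2-(triphenylphosphoranylidene)propanoate (5), CCOC(=O)C(C)=P(c1ccccc1)(c1ccccc1)c1ccccc1
Why: Wittig olefination with a stabilised ylide, which should react with the aldehyde only and give the E-trisubstituted enoate (C3=C4 with C18 and C5).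

Step 4
Reactants: 6 keto enoate
Product: 7 ethyl (2E,5R)-2-methyl-7-(2-methyl-1,3-dioxolan-2-yl)-5-(prop-1-en-2-yl)hept-2-enoate
Conditions: ethylene glycol, PPTS (cat.), benzene, reflux (Dean–Stark)
Reagents that add atoms: ethylene glycol, OCCO
Why: Acid-catalysed ketalisation with azeotropic removal of water; masks the C12 ketone against the hydride and carbanion reagents of steps 5–19, and the weak acid should leave the isopropenyl group in place.

Step 5
Reactants: 7 dioxolane enoate
Product: 8 (2E,5R)-2-methyl-7-(2-methyl-1,3-dioxolan-2-yl)-5-(prop-1-en-2-yl)hept-2-en-1-ol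
Conditions: DIBAL-H (2.5 equiv), CH2Cl2, −78 °C; Rochelle salt
Reagents that add atoms: none
Why: 1,2-Reduction of the enoate to the allylic alcohol by an aluminium hydride; ketal and olefins are inert.

Step 6
Reactants: 8 allylic alcohol
Product: 9 2-[(3R,5E)-7-bromo-6-methyl-3-(prop-1-en-2-yl)hept-5-en-1-yl]-2-methyl-1,3-dioxolane
Conditions: CBr4, PPh3, 2,6-lutidine (cat.), CH2Cl2, 0 °C
Reagents that add atoms: carbon tetrabromide, BrC(Br)(Br)Br
Why: Appel bromination, SN2 at the primary allylic carbon with retention of olefin geometry; the amine buffers traces of HBr so the ketal survives.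

Step 7
Reactants: 9 allylic bromide; 10 acetonitrile
Product: 11 (4E,7R)-4-methyl-9-(2-methyl-1,3-dioxolan-2-yl)-7-(prop-1-en-2-yl)non-4-enenitrile
Conditions: MeCN (4 equiv), n-BuLi (3.5 equiv), THF, −78 °C; then 9, −78 → −20 °C
Reagents that add atoms: acetonitrile (10), CC#N
Why: SN2 alkylation of lithiated acetonitrile by the primary allylic bromide (excess anion against dialkylation) forms C5–C6. The nitrile is a latent C7 aldehyde that is inert to boranes, borohydride and mild acid, and its linear geometry keeps it from attacking the later C4 oxirane carbon.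

Step 8
Reactants: 11 dienyl nitrile
Product: 13 (4E,7R)-7-[(2RS)-1-hydroxypropan-2-yl]-4-methyl-9-(2-methyl-1,3-dioxolan-2-yl)non-4-enenitrile, via B-alkyl-9-BBN adduct 12 (not isolated)
Conditions: 9-BBN (1.3 equiv), THF, 0 °C → rt; then 30% H2O2, 3 M aq. NaOAc, 0 °C → rt
Reagents that add atoms: hydrogen peroxide, OO
Why: Anti-Markovnikov hydroboration–oxidation; 9-BBN should take the 1,1-disubstituted olefin and leave the trisubstituted olefin and the nitrile, and the acetate-buffered oxidation avoids nitrile hydration. No face control is expected at C15, which is corrected in step 11.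

Step 9
Reactants: 13 primary alcohol (C15 epimers)
Product: 14 (2RS,3R,5E)-8-cyano-2,6-dimethyl-3-[2-(2-methyl-1,3-dioxolan-2-yl)ethyl]oct-5-enoic acid
Conditions: TEMPO (cat.), PhI(OAc)2 (2.5 equiv), MeCN/pH 7 phosphate buffer, rt
Reagents that add atoms: water, O
Why: Nitroxyl-catalysed oxidation of the primary alcohol through the aldehyde hydrate to the acid; the buffer protects the ketal and the olefin is not oxidised.

Step 10
Reactants: 14 unsaturated acid (C15 epimers)
Product: 16 hydroxy δ-lactone nitrile (C15 epimer mixture), via (3S,4S)-epoxy acid 15 (not isolated)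
Conditions: L-fructose-derived Shi ketone (0.3 equiv), Oxone, K2CO3, Bu4NHSO4, MeCN/DMM/aq. borate–EDTA buffer, 0 °C; acidify to pH 4, extract; then CSA (cat.), CH2Cl2, 0 °C → rt
Reagents that add atoms: potassium peroxymonosulfate (Oxone), OOS(=O)(=O)[O-].[K+]
Why: Shi epoxidation: the chiral dioxirane adds to the 3E olefin through the spiro transition state and should give the (3S,4S)-oxirane under reagent control. Acid then triggers 6-exo opening by the carboxyl group at C3 with inversion (3R), and the oxirane oxygen stays on C4 as the 4S tertiary alcohol.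

Step 11
Reactants: 16 hydroxy δ-lactone nitrile (C15 epimer mixture)
Product: 17 (3S,4R,6R)-6-[(2S)-4-cyano-2-hydroxybutan-2-yl]-3-methyl-4-[2-(2-methyl-1,3-dioxolan-2-yl)ethyl]oxan-2-one
Conditions: DBU (1 equiv), toluene, 80 °C
Reagents that add atoms: none
Why: Base-mediated epimerisation α to the lactone carbonyl through the enolate; the equilibrium should favour the 15S isomer with C17 equatorial and trans to the C1 side chain, and the minor epimer is separated and resubjected.

Step 12
Reactants: 17 lactone
Product: 18 (4S,5R,7R)-4,5-dihydroxy-7-[(2S)-1-hydroxypropan-2-yl]-4-methyl-9-(2-methyl-1,3-dioxolan-2-yl)nonanenitrile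
Conditions: LiBH4, THF, 0 °C → rt
Reagents that add atoms: none
Why: Borohydride reduction of the lactone to the 3,16-diol; LiBH4 does not reduce nitriles or ketals and the conditions are not basic enough to epimerise C15 before reduction.

Step 13
Reactants: 18 triol
Product: 19 16-O-TBS ether of 18
Conditions: TBSCl (1.1 equiv), imidazole, CH2Cl2, 0 °C
Reagents that add atoms: tert-butyldimethylsilyl chloride, CC(C)(C)[Si](C)(C)Cl
Why: Silylation, selective for the primary hydroxyl over the hindered secondary and tertiary ones.

Step 14
Reactants: 19 silyl ether diol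
Product: 20 3,4-O-isopropylidene-16-O-TBS nitrile
Conditions: 2-methoxypropene, PPTS (cat.), CH2Cl2, 0 °C
Reagents that add atoms: 2-methoxypropene, COC(C)=C
Why: Acid-catalysed acetonide formation; only the vicinal 3,4-diol can close a five-membered dioxolane, and the short, cold, anhydrous treatment should not exchange the C12 ketal.

Step 15
Reactants: 20 acetonide nitrile
Product: 22 C7 aldehyde, via aldimine 21 (not isolated)
Conditions: DIBAL-H (1.5 equiv), toluene, −78 °C; then aq. tartaric acid/Rochelle salt, 0 °C
Reagents that add atoms: water, O
Why: Single hydride addition to the nitrile gives an N-aluminio imine that is stable in the cold and hydrolyses to the aldehyde on mildly acidic work-up; acetals and the silyl ether are unaffected.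

Step 16
Reactants: 23 methyl pent-4-ynoate
Product: 24 methyl 4-iodopent-4-enoate
Conditions: NaI, TMSCl, H2O (0.5 equiv), MeCN, rt
Reagents that add atoms: sodium iodide, [Na+].[I-]
Why: Markovnikov hydroiodination of the terminal alkyne by HI generated in situ gives the 2-iodo-1-alkene that carries C8, C19 and C9–C11.

Step 17
Reactants: 22 C7 aldehyde; 24 methyl 4-iodopent-4-enoate
Product: 25 (7R)-allylic alcohol methyl ester
Conditions: CrCl2 (cat.), chiral 2-(oxazolinyl)aryl sulfonamide ligand, proton sponge, NiCl2·2,9-dimethylphenanthroline (cat.), Mn, Cp2ZrCl2, LiCl, MeCN, rt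
Reagents that add atoms: methyl 4-iodopent-4-enoate (24), COC(=O)CCC(I)=C
Why: Catalytic asymmetric Nozaki–Hiyama–Kishi coupling: nickel activates the C–I bond, the alkenyl group passes to the chiral chromium(III) complex and adds to the aldehyde, forming C7–C8 with the exocyclic methylene in place. The ligand antipode is chosen for Si-face delivery (7R); the nearest resident stereocentre (C4) is 1,4, so catalyst control is expected, and ester, acetals and silyl ether are tolerated.

Step 18
Reactants: 25 allylic alcohol
Product: 26 7-O-TBDPS ether
Conditions: TBDPSCl, imidazole, DMAP (cat.), DMF, 40 °C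
Reagents that add atoms: tert-butyldiphenylsilyl chloride, CC(C)(C)[Si](Cl)(c1ccccc1)c1ccccc1
Why: Silylation of the secondary allylic alcohol with an acid-stable silyl group that survives steps 20–24 and is removed by fluoride at the end.

Step 19
Reactants: 26 methyl ester
Product: 27 C11 aldehyde
Conditions: DIBAL-H (1.1 equiv), CH2Cl2, −78 °C; MeOH, Rochelle salt
Reagents that add atoms: none
Why: Partial reduction of the ester; the tetrahedral aluminium hemiacetal is stable at −78 °C and collapses to the aldehyde on work-up.

Step 20
Reactants: 27 aldehyde ketal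
Product: 28 11,12-seco keto-aldehyde (3,4-acetonide; 7-O-TBDPS; 16-O-TBS)
Conditions: PPTS (cat.), acetone/H2O (10:1), 40 °C
Reagents that add atoms: water, O
Why: Acid-catalysed ketal exchange and hydrolysis; in acetone the isopropylidene acetal is in equilibrium with its own solvent and should persist while the dioxolane is released, and PPTS is too weak to cleave the silyl ethers.

Step 21
Reactants: 28 11,12-seco keto-aldehyde
Product: 30 protected 11E macrocyclic triene, via titanium pinacolate 29 (not isolated)
Conditions: TiCl3(DME)1.5, Zn–Cu, DME, reflux; 28 added by syringe pump over 30 h (final ca. 1 mM); then reflux 5 h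
Reagents that add atoms: none
Why: Low-valent titanium from TiCl3 and Zn–Cu transfers one electron to each carbonyl; the two titanium-bound ketyls couple on the metal to the cyclic 11,12-pinacolate 29, and at reflux both C–O bonds are cleaved on titanium to release the C11=C12 olefin (intramolecular McMurry coupling; the closest known type is keto-aldehyde closure to 14-membered trisubstituted cycloalkenes). The 14-membered carbocycle is closed in the C11–C12 bond-forming event itself, an end-to-end macrocyclisation kept unimolecular by slow addition to the titanium slurry. No stereocentre is created; the deoxygenation is not stereospecific, so the geometry follows product strain and the E isomer should predominate in this ring size; the geometry is to be assigned by NOE and the Z isomer removed. The step needs chemoselectivity for the two carbonyls: the substrate holds no ester, halide or free hydroxyl, the lactone oxygens are tied up as acetonide and silyl ether, and the allylic C7 oxygen is a bulky silyl ether that cannot become a titanium alkoxide, which would invite allylic C–O reduction. Neither carbonyl has an α-stereocentre (C10 and C13 are methylenes), so enolisation on the Lewis-acidic metal cannot erode C1, C3, C4, C7 or C15. The aldehyde, the more easily reduced partner, is kept at very low stationary concentration, which suppresses intermolecular pinacol dimerisation.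

Step 22
Reactants: 30 protected macrocyclic triene
Product: 31 7-O-TBDPS 3,4,16-triol
Conditions: AcOH/THF/H2O (3:1:1), 45 °C
Reagents that add atoms: none
Why: Acid hydrolysis removes the isopropylidene acetal and the primary TBS ether; the secondary TBDPS ether is far more acid-stable and should remain.

Step 23
Reactants: 31 triol
Product: 33 macrocyclic hydroxy δ-lactone (7-O-TBDPS), via lactol 32 (not isolated)
Conditions: TEMPO (cat.), PhI(OAc)2 (3 equiv), CH2Cl2, rt
Reagents that add atoms: none
Why: Oxidative lactonisation: the nitroxyl catalyst oxidises the primary C16 alcohol to the aldehyde, which closes with the C3 hydroxyl to the six-membered lactol and is oxidised again to the lactone. The tertiary hydroxyl and the olefins are inert, and the all-equatorial lactone is the stable C15 epimer.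

Step 24
Reactants: 33 macrocyclic lactone
Product: 34 (11S,12S)-epoxide (7-O-TBDPS ether of the target)
Conditions: L-fructose-derived Shi ketone (0.3–0.5 equiv), Oxone, K2CO3, Bu4NHSO4, MeCN/DMM/aq. borate–EDTA buffer, 0 °C
Reagents that add atoms: potassium peroxymonosulfate (Oxone), OOS(=O)(=O)[O-].[K+]
Why: Shi epoxidation; the dioxirane should take the trisubstituted 11E olefin in preference to the hindered 1,1-disubstituted C8=C19 olefin, and the spiro transition state of this catalyst antipode places oxygen on the face that gives 11S,12S (reagent control).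

Step 25
Reactants: 34 silyl ether
Product: 35 target (1R,3R,4S,7R,11S,12S,15S)
Conditions: TBAF, AcOH (1:1), THF, rt → 40 °C
Reagents that add atoms: none
Why: Fluoride-induced desilylation; the acetic acid buffer keeps the medium from opening the lactone or the oxirane.

## Compound list

1 | (R)-(+)-limonene, (4R)-1-methyl-4-(prop-1-en-2-yl)cyclohex-1-ene | CC1=CC[C@@H](CC1)C(C)=C | starting material
2 | (4R)-limonene 1,2-oxide, cis/trans mixture at the oxirane | CC12OC1C[C@@H](CC2)C(C)=C | intermediate
3 | (4R)-p-menth-8-ene-1,2-diol, trans-diol (not isolated) | CC1(O)C(O)C[C@@H](CC1)C(C)=C | intermediate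
4 | (3R)-6-oxo-3-(prop-1-en-2-yl)heptanal | CC(=O)CC[C@H](CC=O)C(C)=C | intermediate
5 | ethyl 2-(triphenylphosphoranylidene)propanoate | CCOC(=O)C(C)=P(c1ccccc1)(c1ccccc1)c1ccccc1 | starting material
6 | ethyl (2E,5R)-2-methyl-8-oxo-5-(prop-1-en-2-yl)non-2-enoate | CC(=O)CC[C@H](C/C=C(\C)C(=O)OCC)C(C)=C | intermediate
7 | ethyl (2E,5R)-2-methyl-7-(2-methyl-1,3-dioxolan-2-yl)-5-(prop-1-en-2-yl)hept-2-enoate | CC1(OCCO1)CC[C@H](C/C=C(\C)C(=O)OCC)C(C)=C | intermediate
8 | (2E,5R)-2-methyl-7-(2-methyl-1,3-dioxolan-2-yl)-5-(prop-1-en-2-yl)hept-2-en-1-ol | CC1(OCCO1)CC[C@H](C/C=C(\C)CO)C(C)=C | intermediate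
9 | 2-[(3R,5E)-7-bromo-6-methyl-3-(prop-1-en-2-yl)hept-5-en-1-yl]-2-methyl-1,3-dioxolane | CC1(OCCO1)CC[C@H](C/C=C(\C)CBr)C(C)=C | intermediate
10 | acetonitrile | CC#N | starting material
11 | (4E,7R)-4-methyl-9-(2-methyl-1,3-dioxolan-2-yl)-7-(prop-1-en-2-yl)non-4-enenitrile | CC1(OCCO1)CC[C@H](C/C=C(\C)CCC#N)C(C)=C | intermediate
12 | B-alkyl-9-borabicyclo[3.3.1]nonane adduct of 11 at the terminal isopropenyl carbon, C15 epimers (not isolated) | CC1(OCCO1)CC[C@H](C/C=C(\C)CCC#N)C(C)CB1C2CCCC1CCC2 | intermediate
13 | (4E,7R)-7-[(2RS)-1-hydroxypropan-2-yl]-4-methyl-9-(2-methyl-1,3-dioxolan-2-yl)non-4-enenitrile | CC1(OCCO1)CC[C@H](C/C=C(\C)CCC#N)C(C)CO | intermediate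
14 | (2RS,3R,5E)-8-cyano-2,6-dimethyl-3-[2-(2-methyl-1,3-dioxolan-2-yl)ethyl]oct-5-enoic acid | CC1(OCCO1)CC[C@H](C/C=C(\C)CCC#N)C(C)C(O)=O | intermediate
15 | (3S,4S)-3,4-epoxide of 14 (cembrane locants), C15 epimers (not isolated) | CC1(OCCO1)CC[C@H](C[C@@H]2O[C@@]2(C)CCC#N)C(C)C(O)=O | intermediate
16 | (3RS,4R,6R)-6-[(2S)-4-cyano-2-hydroxybutan-2-yl]-3-methyl-4-[2-(2-methyl-1,3-dioxolan-2-yl)ethyl]oxan-2-one | CC1(OCCO1)CC[C@@H]2C[C@@H](OC(=O)C2C)[C@@](C)(O)CCC#N | intermediate
17 | (3S,4R,6R)-6-[(2S)-4-cyano-2-hydroxybutan-2-yl]-3-methyl-4-[2-(2-methyl-1,3-dioxolan-2-yl)ethyl]oxan-2-one | CC1(OCCO1)CC[C@@H]2C[C@@H](OC(=O)[C@H]2C)[C@@](C)(O)CCC#N | intermediate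
18 | (4S,5R,7R)-4,5-dihydroxy-7-[(2S)-1-hydroxypropan-2-yl]-4-methyl-9-(2-methyl-1,3-dioxolan-2-yl)nonanenitrile | CC1(OCCO1)CC[C@H](C[C@@H](O)[C@@](C)(O)CCC#N)[C@H](C)CO | intermediate
19 | 16-O-tert-butyldimethylsilyl ether of 18 (primary hydroxyl silylated) | CC1(OCCO1)CC[C@H](C[C@@H](O)[C@@](C)(O)CCC#N)[C@H](C)CO[Si](C)(C)C(C)(C)C | intermediate
20 | 3,4-O-isopropylidene derivative of 19 (C7 nitrile, C12 dioxolane, 16-O-TBS) | CC1(OCCO1)CC[C@H](C[C@H]2OC(C)(C)O[C@@]2(C)CCC#N)[C@H](C)CO[Si](C)(C)C(C)(C)C | intermediate
21 | C7 aldimine of 20, present as its N-aluminium derivative (not isolated) | CC1(OCCO1)CC[C@H](C[C@H]2OC(C)(C)O[C@@]2(C)CCC=N)[C@H](C)CO[Si](C)(C)C(C)(C)C | intermediate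
22 | C7 aldehyde (3,4-acetonide, C12 dioxolane, 16-O-TBS; 1R,3R,4S,15S) | CC1(OCCO1)CC[C@H](C[C@H]2OC(C)(C)O[C@@]2(C)CCC=O)[C@H](C)CO[Si](C)(C)C(C)(C)C | intermediate
23 | methyl pent-4-ynoate | COC(=O)CCC#C | starting material
24 | methyl 4-iodopent-4-enoate | COC(=O)CCC(I)=C | intermediate
25 | (7R)-allylic alcohol with C8(19) methylene and C11 methyl ester (3,4-acetonide, C12 dioxolane, 16-O-TBS; 1R,3R,4S,7R,15S) | CC1(OCCO1)CC[C@H](C[C@H]2OC(C)(C)O[C@@]2(C)CC[C@@H](O)C(=C)CCC(=O)OC)[C@H](C)CO[Si](C)(C)C(C)(C)C | intermediate
26 | 7-O-tert-butyldiphenylsilyl ether of 25 | CC1(OCCO1)CC[C@H](C[C@H]2OC(C)(C)O[C@@]2(C)CC[C@@H](O[Si](c3ccccc3)(c3ccccc3)C(C)(C)C)C(=C)CCC(=O)OC)[C@H](C)CO[Si](C)(C)C(C)(C)C | intermediate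
27 | C11 aldehyde with C12 still as dioxolane (3,4-acetonide, 7-O-TBDPS, 16-O-TBS) | CC1(OCCO1)CC[C@H](C[C@H]2OC(C)(C)O[C@@]2(C)CC[C@@H](O[Si](c3ccccc3)(c3ccccc3)C(C)(C)C)C(=C)CCC=O)[C@H](C)CO[Si](C)(C)C(C)(C)C | intermediate
28 | 11,12-seco keto-aldehyde: C11 aldehyde, C12 methyl ketone, C8(19) methylene, 3,4-acetonide, 7-O-TBDPS, 16-O-TBS (1R,3R,4S,7R,15S) | CC(=O)CC[C@H](C[C@H]1OC(C)(C)O[C@@]1(C)CC[C@@H](O[Si](c2ccccc2)(c2ccccc2)C(C)(C)C)C(=C)CCC=O)[C@H](C)CO[Si](C)(C)C(C)(C)C | intermediate
29 | macrocyclic 11,12-pinacolate, drawn as the free diol, both oxygens titanium-bound in the flask, C11/C12 unassigned (not isolated) | C=C1CCC(O)C(C)(O)CC[C@H](C[C@H]2OC(C)(C)O[C@@]2(C)CC[C@H]1O[Si](c1ccccc1)(c1ccccc1)C(C)(C)C)[C@H](C)CO[Si](C)(C)C(C)(C)C | intermediate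
30 | protected 11E macrocyclic triene: 14-membered ring, 3,4-acetonide, 7-O-TBDPS, 16-O-TBS (1R,3R,4S,7R,15S) | C=C1CC/C=C(\C)CC[C@H](C[C@H]2OC(C)(C)O[C@@]2(C)CC[C@H]1O[Si](c1ccccc1)(c1ccccc1)C(C)(C)C)[C@H](C)CO[Si](C)(C)C(C)(C)C | intermediate
31 | 11E macrocyclic 3,4,16-triol, 7-O-TBDPS | C=C1CC/C=C(\C)CC[C@H](C[C@@H](O)[C@@](C)(O)CC[C@H]1O[Si](c1ccccc1)(c1ccccc1)C(C)(C)C)[C@H](C)CO | intermediate
32 | macrocyclic lactol (C16 hemiacetal to O3), anomers (not isolated) | C=C1CC/C=C(\C)CC[C@@H]2C[C@@H](OC(O)[C@H]2C)[C@@](C)(O)CC[C@H]1O[Si](c1ccccc1)(c1ccccc1)C(C)(C)C | intermediate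
33 | 11E macrocyclic hydroxy δ-lactone, 7-O-TBDPS (1R,3R,4S,7R,15S) | C=C1CC/C=C(\C)CC[C@@H]2C[C@@H](OC(=O)[C@H]2C)[C@@](C)(O)CC[C@H]1O[Si](c1ccccc1)(c1ccccc1)C(C)(C)C | intermediate
34 | 7-O-TBDPS ether of the target, (11S,12S)-epoxide | C=C1CC[C@@H]2O[C@@]2(C)CC[C@@H]2C[C@@H](OC(=O)[C@H]2C)[C@@](C)(O)CC[C@H]1O[Si](c1ccccc1)(c1ccccc1)C(C)(C)C | intermediate
35 | CNP0262409.1, (1R,3R,4S,7R,11S,12S,15S)-11,12-epoxy-4,7-dihydroxycembr-8(19)-en-16,3-olide | C=C1CC[C@@H]2O[C@@]2(C)CC[C@@H]2C[C@@H](OC(=O)[C@H]2C)[C@@](C)(O)CC[C@H]1O | target

## Step count and risk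

Total: 25 steps (24 in the main line, one for the arm). Longest linear sequence: 24 steps from 1 (steps 1–15 and 17–25).

**Step 21 (key step).** The most likely failures are intermolecular coupling to oligomers if the stationary concentration is too high, a stall at the pinacolate, and an unfavourable E/Z ratio because the deoxygenation is not stereospecific. Reductive loss of the allylic C7 silyloxy group on the titanium surface is a lesser risk. Fallback: set out from 28, convert both carbonyls to methylenes with methylenetriphenylphosphorane to give the 11,12-bis-methylene tetraene F1, and close the same C11=C12 bond by ring-closing metathesis with a second-generation ruthenium alkylidene under high dilution. The monosubstituted C11 olefin and the 1,1-disubstituted C12 olefin give the trisubstituted ring olefin with loss of ethylene, and the hindered C8=C19 olefin should stay out. After separation of geometric isomers the route is rejoined at 30.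

**Step 10.** The likely failures are incomplete face selection by the dioxirane on the carboxylate salt of a substrate whose only resident stereocentre is two atoms away, and competing 7-endo opening at the tertiary C4 under acid. Fallback: set out from 8 and use hydroxyl-directed, reagent-controlled epoxidation. Sharpless asymmetric epoxidation with L-(+)-diethyl tartrate should give the (3S,4S)-epoxy alcohol F2, by analogy with E-2-alkenols giving (2S,3S)-epoxy alcohols. Its triflate F3, made and used cold, is displaced by lithiated acetonitrile to give the epoxy nitrile F4. 9-BBN hydroboration through the borane F5 and buffered oxidation give the epoxy alcohol F6, and nitroxyl oxidation as in step 9 gives 15. Acid closure then rejoins the route at 16.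

**Step 17.** The likely failure is insufficient catalyst control at C7, or slow turnover with a 1,1-disubstituted iodide. Fallback: set out from 22 and 24 and couple them with achiral chromium(II) chloride and catalytic nickel to the C7-epimeric allylic alcohols F7. Oxidise with Dess–Martin periodinane to the α-methylene ketone F8, and reduce with the (S)-oxazaborolidine and borane (Corey–Bakshi–Shibata reduction). With the branched alkenyl group acting as the large substituent, this should give the 7R alcohol, and the route is rejoined at 25.

**Step 24.** The likely failures are the ring conformation overriding the catalyst so that oxygen arrives on the wrong face, and slow opening of the lactone in the basic buffer. Fallback: set out from 33 and use substrate control with the opposite facial sense to a direct oxygen transfer. N-bromosuccinimide in aqueous THF gives the (11R,12S)-bromohydrin F9 (bromonium on the exposed face, water at C12 from the other). Potassium carbonate in acetone closes it with inversion at C11, which places the oxirane oxygen on the face opposite to the one an electrophile attacks, and the route is rejoined at 34. If the exposed face is instead the required one, a buffered peracid does the same job directly.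

## Further compounds

F1 | step 21 | 11,12-bis-methylene tetraene from 28 (C11 vinyl, C12 isopropenyl; 3,4-acetonide, 7-O-TBDPS, 16-O-TBS) | CC(=C)CC[C@H](C[C@H]1OC(C)(C)O[C@@]1(C)CC[C@@H](O[Si](c2ccccc2)(c2ccccc2)C(C)(C)C)C(=C)CCC=C)[C@H](C)CO[Si](C)(C)C(C)(C)C
F2 | step 10 | (3S,4S)-epoxy alcohol from 8 (cembrane locants; C5 hydroxymethyl) | CC1(OCCO1)CC[C@H](C[C@@H]2O[C@@]2(C)CO)C(C)=C
F3 | step 10 | trifluoromethanesulfonate of F2 | CC1(OCCO1)CC[C@H](C[C@@H]2O[C@@]2(C)COS(=O)(=O)C(F)(F)F)C(C)=C
F4 | step 10 | (3S,4S)-epoxy nitrile with isopropenyl group | CC1(OCCO1)CC[C@H](C[C@@H]2O[C@@]2(C)CCC#N)C(C)=C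
F5 | step 10 | B-alkyl-9-borabicyclo[3.3.1]nonane adduct of F4, C15 epimers | CC1(OCCO1)CC[C@H](C[C@@H]2O[C@@]2(C)CCC#N)C(C)CB1C2CCCC1CCC2
F6 | step 10 | (3S,4S)-epoxy nitrile with C16 primary alcohol, C15 epimers | CC1(OCCO1)CC[C@H](C[C@@H]2O[C@@]2(C)CCC#N)C(C)CO
F7 | step 17 | C7-epimeric mixture of allylic alcohol 25 | CC1(OCCO1)CC[C@H](C[C@H]2OC(C)(C)O[C@@]2(C)CCC(O)C(=C)CCC(=O)OC)[C@H](C)CO[Si](C)(C)C(C)(C)C
F8 | step 17 | C7 ketone (α-methylene ketone) corresponding to 25 | CC1(OCCO1)CC[C@H](C[C@H]2OC(C)(C)O[C@@]2(C)CCC(=O)C(=C)CCC(=O)OC)[C@H](C)CO[Si](C)(C)C(C)(C)C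
F9 | step 24 | (11R,12S)-11-bromo-12-hydroxy derivative of 33 | C=C1CC[C@@H](Br)[C@@](C)(O)CC[C@@H]2C[C@@H](OC(=O)[C@H]2C)[C@@](C)(O)CC[C@H]1O[Si](c1ccccc1)(c1ccccc1)C(C)(C)C
A1 | alternative 1 | macrocyclic C3-O-(2-bromo-1-ethoxypropyl) acetal with C1=C14 olefin (E assumed), 4-O-TES, 7-O-TBS, 11,12-epoxide | C=C1CC[C@@H]2O[C@@]2(C)C/C=C/C[C@@H](OC(OCC)C(C)Br)[C@@](C)(O[Si](CC)(CC)CC)CC[C@H]1O[Si](C)(C)C(C)(C)C
A2 | alternative 1 | bicyclic lactol ethyl acetal (anomeric mixture), 4-O-TES, 7-O-TBS | C=C1CC[C@@H]2O[C@@]2(C)CC[C@@H]2C[C@@H](OC(OCC)[C@H]2C)[C@@](C)(O[Si](CC)(CC)CC)CC[C@H]1O[Si](C)(C)C(C)(C)C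
A3 | alternative 2 | S-ethyl E-enethioate C16–C15=C1–C2 with 3,4-acetonide, 7-O-TBS, C9 PMB ether | CCSC(=O)/C=C/C[C@H]1OC(C)(C)O[C@@]1(C)CC[C@@H](O[Si](C)(C)C(C)(C)C)C(=C)COCc1ccc(OC)cc1
A4 | alternative 2 | C10–C14 Grignard reagent, (E)-5-(tert-butyldimethylsilyloxy)-3-methylpent-3-enylmagnesium bromide | Br[Mg]CC/C(C)=C/CO[Si](C)(C)C(C)(C)C
A5 | alternative 2 | open-chain C1–C20 thioester | CCSC(=O)[C@@H](C)[C@H](CC/C(C)=C/CO[Si](C)(C)C(C)(C)C)C[C@H]1OC(C)(C)O[C@@]1(C)CC[C@@H](O[Si](C)(C)C(C)(C)C)C(=C)COCc1ccc(OC)cc1
A6 | alternative 3 | macrocyclic 3E,11E-diene C16 acid, 7-O-TBS | C=C1CC/C=C(\C)CC[C@H](C/C=C(\C)CC[C@H]1O[Si](C)(C)C(C)(C)C)[C@H](C)C(O)=O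
A7 | alternative 3 | 7-O-TBS ether of the target | C=C1CC[C@@H]2O[C@@]2(C)CC[C@@H]2C[C@@H](OC(=O)[C@H]2C)[C@@](C)(O)CC[C@H]1O[Si](C)(C)C(C)(C)C
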